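**Plan**
1. Retrosynthesis: after the two tropolone O-methyl groups are removed, both pyran C–O bonds are cut with allylic transposition. These are O1–C2 in the C3-methyl half and O1'–C2' in the other half (pyran atoms O1, C2, C3, C4; primed in the second half).
2. This works because C2 and C2' are the two ends of the (E,E)-diene Ca=Cb–Cc=Cd that links the dihydropyran rings. Moving each ring-oxygen bond inward (C2 to Cb, C2' to Cc) turns this 1,6-dioxy-2,4-diene into a C2=Ca–Cb(OH)–Cc(OH)–Cd=C2' diene-diol carrying two free 4-hydroxytropone arms.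
3. The two alkenes of that diol are cut by cross-metathesis into (3R,4R)-hexa-1,5-diene-3,4-diol (from D-mannitol) and two terminal-alkene arms. Each arm is cut at the tropone C5–CH2 bond (Negishi coupling) back to one 5-bromotropone.
4. The bromotropone comes from 2-methylphenol by Birch reduction, dibromocarbene addition, dihydroxylation and oxidative ring enlargement.
5. Forward order: seven-membered ring, side chains, chain assembly by two metatheses, both pyran rings in one palladium-catalysed step, demethylation.
6. Stereochemistry: C3 from a copper-catalysed asymmetric allylic methylation; C2 and C2' from the mannitol-derived carbinols Cb and Cc by 1,3-chirality transfer.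

Key step: step 16

Remark: O-methylation in step 6 can occur on either tropolone oxygen, and the route assumes the isomer named there can be separated. The bicyclic intermediates of steps 3 to 5 are racemic (relative configuration drawn) because their stereocentres vanish in step 5. In step 16 the unbranched half is assumed to close first, which only affects how the unisolated intermediate is drawn.

**Route**

Step 1
Reactants: 1 2-methylphenol
Product: 2 1-(methoxymethoxy)-2-methylbenzene
Conditions: NaH, THF, 0 °C; chloromethyl methyl ether, 0 → 20 °C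
Reagents that add atoms: chloromethyl methyl ether, COCCl
Why: Williamson-type O-alkylation of the sodium phenoxide gives an acetal ether that should survive dissolving metal, base and oxidation and is later removed by mild acid.

Step 2
Reactants: 2 1-(methoxymethoxy)-2-methylbenzene
Product: 3 1-(methoxymethoxy)-2-methylcyclohexa-1,4-diene
Conditions: Li, NH3 (l), t-BuOH, THF, −78 → −33 °C; then MeOH, H2O
Reagents that add atoms: none
Why: Birch reduction of the aryl ether protonates the unsubstituted ortho carbon and the carbon para to it, so the oxygen and the methyl group should remain on one tetrasubstituted enol-ether double bond of the 1,4-diene.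

Step 3
Reactants: 3 1-(methoxymethoxy)-2-methylcyclohexa-1,4-diene
Product: 4 rac-7,7-dibromo-1-(methoxymethoxy)-6-methylbicyclo[4.1.0]hept-3-ene (cis-fused)
Conditions: CHBr3, KOt-Bu, pentane, −20 → 0 °C
Reagents that add atoms: bromoform, BrC(Br)Br
Why: Dibromocarbene (Doering–Hoffmann conditions) is electrophilic and should add in a concerted [2+1] cycloaddition to the electron-rich tetrasubstituted enol-ether alkene rather than the disubstituted one; the cis fusion follows from the concerted addition and the racemic centres are lost in step 5.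

Step 4
Reactants: 4 rac-7,7-dibromo-1-(methoxymethoxy)-6-methylbicyclo[4.1.0]hept-3-ene
Product: 5 rac-7,7-dibromo-1-(methoxymethoxy)-6-methylbicyclo[4.1.0]heptane-3,4-diol (cis-diol on the face away from the CBr2 bridge)
Conditions: OsO4 (2 mol%), N-methylmorpholine N-oxide, acetone/H2O, 0 → 20 °C
Reagents that add atoms: N-methylmorpholine N-oxide, C[N+]1([O-])CCOCC1; water, O
Why: Upjohn dihydroxylation adds syn to the remaining alkene from the face not shielded by the endo bromine; the diol configuration does not matter because both carbinols become carbonyl carbons in the next step.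

Step 5
Reactants: 5 rac-7,7-dibromo-1-(methoxymethoxy)-6-methylbicyclo[4.1.0]heptane-3,4-diol
Product: 7 5-bromo-2-hydroxy-4-(methoxymethoxy)-6-methylcyclohepta-2,4,6-trien-1-one, via bicyclic 1,2-diketone 6 (not isolated)
Conditions: (CF3CO)2O, DMSO, CH2Cl2, −60 °C; then Et3N, −60 → 20 °C
Reagents that add atoms: none
Why: Swern-type oxidation gives the 1,2-diketone, whose enolate should open the cyclopropane C1–C6 bond with loss of bromide and tautomerise to the tropolone, the established ring enlargement of gem-dibromocyclopropane-fused cyclohexanediols to 5-bromotropolones; the carbene carbon becomes C5 with its bromine, between the acetal oxygen on C4 and the methyl on C6.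

Step 6
Reactants: 7 5-bromo-2-hydroxy-4-(methoxymethoxy)-6-methylcyclohepta-2,4,6-trien-1-one
Product: 8 5-bromo-2-methoxy-4-(methoxymethoxy)-6-methylcyclohepta-2,4,6-trien-1-one
Conditions: MeI, K2CO3, acetone, 20 °C
Reagents that add atoms: iodomethane, CI
Why: Williamson O-methylation masks the chelating tropolone for the metal-catalysed steps; the tropolonate is ambident, so the regioisomeric methyl ether is expected as a by-product to be removed by chromatography.

Step 7
Reactants: 9 (E)-1,4-dibromobut-2-ene
Product: 10 (3S)-4-bromo-3-methylbut-1-ene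
Conditions: MeMgBr, CuBr·SMe2 (3 mol%), BINOL-derived phosphoramidite ligand O,O'-(1,1'-binaphthyl-2,2'-diyl) N,N-bis[1-(2-methoxyphenyl)ethyl]phosphoramidite (enantiomer chosen to give the S bromide), CH2Cl2, −78 °C
Reagents that add atoms: methylmagnesium bromide, C[Mg]Br
Why: Copper-catalysed asymmetric allylic alkylation with a Grignard reagent proceeds SN2' on the allylic bromide, and the chiral copper–phosphoramidite complex selects the alkene face, setting the methyl-bearing centre (future C3) as S in the bromide.

Step 8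
Reactants: 10 (3S)-4-bromo-3-methylbut-1-ene; 8 5-bromo-2-methoxy-4-(methoxymethoxy)-6-methylcyclohepta-2,4,6-trien-1-one
Product: 12 2-methoxy-4-(methoxymethoxy)-6-methyl-5-[(2R)-2-methylbut-3-en-1-yl]cyclohepta-2,4,6-trien-1-one, via alkylzinc bromide 11 (not isolated)
Conditions: 10, Zn dust (activated with BrCH2CH2Br, Me3SiCl), LiCl, THF, 40 °C; then 8, Pd(OAc)2 (3 mol%), SPhos (2-dicyclohexylphosphino-2',6'-dimethoxybiphenyl, 6 mol%), THF, 25 → 50 °C
Reagents that add atoms: none
Why: Zinc insertion into the primary C–Br bond leaves the adjacent stereocentre untouched, and Negishi sp2–sp3 coupling with a bulky biarylphosphine (fast reductive elimination at a di-ortho-substituted centre, little β-hydride elimination) forms the tropone C5–CH2 bond; the centre keeps its spatial arrangement and is R only because the CIP priorities change.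

Step 9
Reactants: 8 5-bromo-2-methoxy-4-(methoxymethoxy)-6-methylcyclohepta-2,4,6-trien-1-one; 13 but-3-en-1-ylzinc bromide (commercial THF solution)
Product: 14 5-(but-3-en-1-yl)-2-methoxy-4-(methoxymethoxy)-6-methylcyclohepta-2,4,6-trien-1-one
Conditions: Pd(OAc)2 (3 mol%), SPhos (6 mol%), THF, 25 → 50 °C
Reagents that add atoms: none
Why: The same Negishi sp2–sp3 coupling installs the unbranched four-carbon arm; alkylzinc halides should not add to the tropone carbonyl.

Step 10
Reactants: 15 D-mannitol
Product: 16 2,3,4,5-tetra-O-acetyl-1,6-dibromo-1,6-dideoxy-D-mannitol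
Conditions: acetyl bromide, 1,4-dioxane, 20 °C; then Ac2O, pyridine, 20 °C
Reagents that add atoms: acetyl bromide, CC(=O)Br; acetic anhydride, CC(=O)OC(C)=O
Why: Acetyl bromide converts each terminal 1,2-diol through an acetoxonium ion that bromide opens at the primary carbon, and acetylation completes the tetraacetate; C2–C5 are not inverted.

Step 11
Reactants: 16 2,3,4,5-tetra-O-acetyl-1,6-dibromo-1,6-dideoxy-D-mannitol
Product: 17 (3R,4R)-hexa-1,5-diene-3,4-diyl diacetate
Conditions: Zn dust, NaOAc, AcOH, 20 → 60 °C
Reagents that add atoms: none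
Why: Zinc-mediated reductive 1,2-elimination of the two vicinal bromo acetates (Boord-type olefin synthesis) forms both vinyl groups and removes C2 and C5 as stereocentres, leaving C3 and C4 of mannitol as the R,R pair.

Step 12
Reactants: 17 (3R,4R)-hexa-1,5-diene-3,4-diyl diacetate
Product: 18 (3R,4R)-hexa-1,5-diene-3,4-diol
Conditions: K2CO3 (cat.), MeOH, 20 °C
Reagents that add atoms: none
Why: Base-catalysed transesterification (Zemplén-type methanolysis) frees the diol without touching the carbinol centres.

Step 13
Reactants: 12 2-methoxy-4-(methoxymethoxy)-6-methyl-5-[(2R)-2-methylbut-3-en-1-yl]cyclohepta-2,4,6-trien-1-one; 18 (3R,4R)-hexa-1,5-diene-3,4-diol (4 equiv)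
Product: 19 5-[(2R,3E,5R,6R)-5,6-dihydroxy-2-methylocta-3,7-dien-1-yl]-2-methoxy-4-(methoxymethoxy)-6-methylcyclohepta-2,4,6-trien-1-one
Conditions: second-generation Hoveyda–Grubbs catalyst RuCl2(H2IMes)(=CH-C6H4-2-Oi-Pr) (10 mol%), CH2Cl2, 40 °C, argon sparge
Reagents that add atoms: none
Why: Olefin cross-metathesis joins the methyl-branched terminal alkene to one vinyl group of the diol; both partners homodimerise slowly, the excess of diol should suppress double reaction, and the disubstituted alkene should form E under thermodynamic control.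

Step 14
Reactants: 19 5-[(2R,3E,5R,6R)-5,6-dihydroxy-2-methylocta-3,7-dien-1-yl]-2-methoxy-4-(methoxymethoxy)-6-methylcyclohepta-2,4,6-trien-1-one; 14 5-(but-3-en-1-yl)-2-methoxy-4-(methoxymethoxy)-6-methylcyclohepta-2,4,6-trien-1-one (2 equiv)
Product: 20 5,5'-[(2R,3E,5R,6R,7E)-5,6-dihydroxy-2-methyldeca-3,7-diene-1,10-diyl]bis[2-methoxy-4-(methoxymethoxy)-6-methylcyclohepta-2,4,6-trien-1-one]
Conditions: second-generation Hoveyda–Grubbs catalyst RuCl2(H2IMes)(=CH-C6H4-2-Oi-Pr) (5 mol%), CH2Cl2, 40 °C
Reagents that add atoms: none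
Why: The second cross-metathesis pairs a fast-reacting unbranched terminal alkene (in excess) with the remaining slowly dimerising allylic-alcohol vinyl group, a selective pairing that should give the E-alkene; the alkene made in step 13, flanked by two branched carbons, should not re-enter metathesis.

Step 15
Reactants: 20 5,5'-[(2R,3E,5R,6R,7E)-5,6-dihydroxy-2-methyldeca-3,7-diene-1,10-diyl]bis[2-methoxy-4-(methoxymethoxy)-6-methylcyclohepta-2,4,6-trien-1-one]
Product: 21 5,5'-[(2R,3E,5R,6R,7E)-5,6-dihydroxy-2-methyldeca-3,7-diene-1,10-diyl]bis(4-hydroxy-2-methoxy-6-methylcyclohepta-2,4,6-trien-1-one)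
Conditions: HCl (cat.) in MeOH, 0 → 20 °C
Reagents that add atoms: none
Why: Acid-catalysed acetal exchange removes the two methoxymethyl groups, which sit on vinylogous-acid oxygens and should therefore cleave much faster than the allylic diol ionises or the methyl ethers hydrolyse.

Step 16
Reactants: 21 5,5'-[(2R,3E,5R,6R,7E)-5,6-dihydroxy-2-methyldeca-3,7-diene-1,10-diyl]bis(4-hydroxy-2-methoxy-6-methylcyclohepta-2,4,6-trien-1-one)
Product: 23 (2R,3R)-8-methoxy-2-{(1E,3E)-4-[(2R)-8-methoxy-5-methyl-7-oxo-2,3,4,7-tetrahydrocyclohepta[b]pyran-2-yl]buta-1,3-dien-1-yl}-3,5-dimethyl-3,4-dihydrocyclohepta[b]pyran-7(2H)-one, via mono-cyclised dienol 22 (not isolated)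
Conditions: PdCl2(MeCN)2 (10 mol%), THF, 0 → 20 °C
Reagents that add atoms: none
Why: Proposed new method: PdCl2(MeCN)2 (divalent palladium) is expected to bind each alkene on the face of its allylic hydroxyl, the ring hydroxyl then adds to C2 (or C2') and palladium-bound hydroxide leaves from Cb (or Cc) on the same face, a net syn-SN2' displacement that frees the catalyst and water. The closest known reaction type is the PdCl2(MeCN)2-catalysed dehydrative cyclisation of hydroxy allylic alcohols to 2-alkenyl tetrahydropyrans with 1,3-chirality transfer, here run twice on one vicinal diol with a 4-hydroxytropone oxygen as nucleophile. Both pyran rings close 6-exo-trig, forming O1–C2 and O1'–C2'. C2 is set R by (R)-Cb and C2' is set R by (R)-Cc, because displacement through the conformer with the carbinol hydrogen eclipsing the alkene (least allylic 1,3-strain) gives the E-alkene and delivers oxygen to the face from which hydroxide departs; the C3 methyl group then lies equatorial and trans to the new C2 substituent, so the preset centre is matched. The step needs six-ring closure and stereospecific displacement rather than ionisation of the doubly allylic alcohol 22; the six-atom spacing of each nucleophile from its alkene terminus secures the first, and a neutral solvent, low temperature and absence of added acid are meant to secure the second. Both carbinol stereocentres are consumed and both E-alkenes of the diene are created.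

Step 17
Reactants: 23 bis(methyl ether) of the target
Product: 24 (2R,3R)-8-hydroxy-2-{(1E,3E)-4-[(2R)-8-hydroxy-5-methyl-7-oxo-2,3,4,7-tetrahydrocyclohepta[b]pyran-2-yl]buta-1,3-dien-1-yl}-3,5-dimethyl-3,4-dihydrocyclohepta[b]pyran-7(2H)-one (CNP0332980.1)
Conditions: LiOH·H2O, THF/H2O, 45 °C; then AcOH to pH 5
Reagents that add atoms: lithium hydroxide, [Li+].[OH-]
Why: Alkaline hydrolysis of a 2-methoxytropone is a vinylogous ester saponification (hydroxide adds at the methoxy-bearing carbon C8 and methoxide leaves); the tropolonate formed is deactivated toward further attack, so the pyran oxygens and the dienyl C–O bonds should be spared and no stereocentre is touched.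

**Compound list**
1 | 2-methylphenol | Cc1ccccc1O | starting material
2 | 1-(methoxymethoxy)-2-methylbenzene | COCOc1ccccc1C | intermediate
3 | 1-(methoxymethoxy)-2-methylcyclohexa-1,4-diene | COCOC1=C(C)CC=CC1 | intermediate
4 | rac-7,7-dibromo-1-(methoxymethoxy)-6-methylbicyclo[4.1.0]hept-3-ene, cis-fused (one enantiomer drawn) | COCO[C@]12CC=CC[C@@]1(C)C2(Br)Br | intermediate
5 | rac-7,7-dibromo-1-(methoxymethoxy)-6-methylbicyclo[4.1.0]heptane-3,4-diol, cis-diol anti to the CBr2 bridge (one enantiomer drawn) | COCO[C@]12C[C@H](O)[C@H](O)C[C@@]1(C)C2(Br)Br | intermediate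
6 | rac-7,7-dibromo-1-(methoxymethoxy)-6-methylbicyclo[4.1.0]heptane-3,4-dione | COCO[C@]12CC(=O)C(=O)C[C@@]1(C)C2(Br)Br | intermediate (not isolated)
7 | 5-bromo-2-hydroxy-4-(methoxymethoxy)-6-methylcyclohepta-2,4,6-trien-1-one | COCOc1cc(O)c(=O)cc(C)c1Br | intermediate
8 | 5-bromo-2-methoxy-4-(methoxymethoxy)-6-methylcyclohepta-2,4,6-trien-1-one | COCOc1cc(OC)c(=O)cc(C)c1Br | intermediate
9 | (E)-1,4-dibromobut-2-ene | BrC/C=C/CBr | starting material
10 | (3S)-4-bromo-3-methylbut-1-ene | BrC[C@@H](C)C=C | intermediate
11 | [(2S)-2-methylbut-3-en-1-yl]zinc bromide | Br[Zn]C[C@@H](C)C=C | intermediate (not isolated)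
12 | 2-methoxy-4-(methoxymethoxy)-6-methyl-5-[(2R)-2-methylbut-3-en-1-yl]cyclohepta-2,4,6-trien-1-one | COCOc1cc(OC)c(=O)cc(C)c1C[C@@H](C)C=C | intermediate
13 | but-3-en-1-ylzinc bromide | C=CCC[Zn]Br | starting material
14 | 5-(but-3-en-1-yl)-2-methoxy-4-(methoxymethoxy)-6-methylcyclohepta-2,4,6-trien-1-one | COCOc1cc(OC)c(=O)cc(C)c1CCC=C | intermediate
15 | D-mannitol | OC[C@@H](O)[C@@H](O)[C@H](O)[C@H](O)CO | starting material
16 | 2,3,4,5-tetra-O-acetyl-1,6-dibromo-1,6-dideoxy-D-mannitol | BrC[C@@H](OC(C)=O)[C@@H](OC(C)=O)[C@H](OC(C)=O)[C@H](OC(C)=O)CBr | intermediate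
17 | (3R,4R)-hexa-1,5-diene-3,4-diyl diacetate | C=C[C@@H](OC(C)=O)[C@H](OC(C)=O)C=C | intermediate
18 | (3R,4R)-hexa-1,5-diene-3,4-diol | C=C[C@@H](O)[C@H](O)C=C | intermediate
19 | 5-[(2R,3E,5R,6R)-5,6-dihydroxy-2-methylocta-3,7-dien-1-yl]-2-methoxy-4-(methoxymethoxy)-6-methylcyclohepta-2,4,6-trien-1-one | COCOc1cc(OC)c(=O)cc(C)c1C[C@@H](C)/C=C/[C@@H](O)[C@H](O)C=C | intermediate
20 | 5,5'-[(2R,3E,5R,6R,7E)-5,6-dihydroxy-2-methyldeca-3,7-diene-1,10-diyl]bis[2-methoxy-4-(methoxymethoxy)-6-methylcyclohepta-2,4,6-trien-1-one] | COCOc1cc(OC)c(=O)cc(C)c1C[C@@H](C)/C=C/[C@@H](O)[C@H](O)/C=C/CCc1c(C)cc(=O)c(OC)cc1OCOC | intermediate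
21 | 5,5'-[(2R,3E,5R,6R,7E)-5,6-dihydroxy-2-methyldeca-3,7-diene-1,10-diyl]bis(4-hydroxy-2-methoxy-6-methylcyclohepta-2,4,6-trien-1-one) | Cc1cc(=O)c(OC)cc(O)c1C[C@@H](C)/C=C/[C@@H](O)[C@H](O)/C=C/CCc1c(C)cc(=O)c(OC)cc1O | intermediate
22 | 4-hydroxy-5-{(2R,3E,5R,6E)-5-hydroxy-7-[(2R)-8-methoxy-5-methyl-7-oxo-2,3,4,7-tetrahydrocyclohepta[b]pyran-2-yl]-2-methylhepta-3,6-dien-1-yl}-2-methoxy-6-methylcyclohepta-2,4,6-trien-1-one | Cc1cc(=O)c(OC)cc(O)c1C[C@@H](C)/C=C/[C@@H](O)/C=C/[C@H]1CCc2c(C)cc(=O)c(OC)cc2O1 | intermediate (not isolated)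
23 | (2R,3R)-8-methoxy-2-{(1E,3E)-4-[(2R)-8-methoxy-5-methyl-7-oxo-2,3,4,7-tetrahydrocyclohepta[b]pyran-2-yl]buta-1,3-dien-1-yl}-3,5-dimethyl-3,4-dihydrocyclohepta[b]pyran-7(2H)-one | Cc1cc(=O)c(OC)cc2c1C[C@@H](C)[C@H](/C=C/C=C/[C@H]1CCc3c(C)cc(=O)c(OC)cc3O1)O2 | intermediate
24 | (2R,3R)-8-hydroxy-2-{(1E,3E)-4-[(2R)-8-hydroxy-5-methyl-7-oxo-2,3,4,7-tetrahydrocyclohepta[b]pyran-2-yl]buta-1,3-dien-1-yl}-3,5-dimethyl-3,4-dihydrocyclohepta[b]pyran-7(2H)-one | Cc1cc(=O)c(O)cc2c1C[C@@H](C)[C@H](/C=C/C=C/[C@H]1CCc3c(C)cc(=O)c(O)cc3O1)O2 | target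

**Step count**
Total: 17 steps. Longest linear sequence: 12 steps (steps 1–6, 8, 13–17, from 2-methylphenol).

**Steps most likely to fail**

Step 16 (labelled). What may go wrong: ionisation of the doubly allylic alcohol in 22, or of the first-formed dienylic C–O bond, may outrun the palladium-bound displacement, so chirality transfer to the second ring is lost; the diol and the acidic hydroxyls may also sequester the catalyst. Fallback with known chemistry, setting out from 20: acetylation (Ac2O, pyridine, DMAP) should give the 5,6-di-O-acetate of 20 F1. Acidic methanol (as in step 15) should then give the 5,6-di-O-acetate of 21 F2. Both rings are closed by intramolecular Tsuji–Trost allylic etherification with zerovalent palladium (Pd2(dba)3, PPh3 or a chiral diphosphine, Et3N, THF, 20 °C). Ionisation anti to acetate and attack of the tropone oxygen anti to palladium at the allyl terminus six atoms away give net retention with allylic transposition, the same stereochemical course, and the route is rejoined at 23.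

Step 5. What may go wrong: the donor oxygen on C1 may assist ionisation of a C7–Br bond, so the cyclopropane opens in the other sense (with loss of the methoxymethyl group) during dihydroxylation or oxidation, before the enolate-driven opening can occur. Fallback, setting out from 3: dichlorocarbene (CHCl3, 50% aq. NaOH, BnEt3NCl) should give rac-7,7-dichloro-1-(methoxymethoxy)-6-methylbicyclo[4.1.0]hept-3-ene F3, whose C–Cl bonds ionise far less readily. Dihydroxylation as in step 4 gives the dichloro diol F4. Oxidation as in step 5 (with warming or DBU for the opening) passes through the dichloro diketone F5 to 5-chloro-2-hydroxy-4-(methoxymethoxy)-6-methylcyclohepta-2,4,6-trien-1-one F6. Methylation as in step 6 gives 5-chloro-2-methoxy-4-(methoxymethoxy)-6-methylcyclohepta-2,4,6-trien-1-one F7. F7 is used in place of 8 in the Negishi couplings (the same Pd(OAc)2/SPhos system should activate this electron-poor C–Cl bond), and the route is rejoined at 12 and 14.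

Step 13. What may go wrong: productive metathesis at an alkene flanked by two branched allylic carbons may be slow, so homodimerisation of the diol and ruthenium-hydride isomerisation of the allylic alcohol take over. Fallback, reversing the order of bond formation on this side and setting out from 18, 14, 10 and 8: cross-metathesis of 14 with excess 18 should give the unbranched mono-adduct 5-[(3E,5R,6R)-5,6-dihydroxyocta-3,7-dien-1-yl]-2-methoxy-4-(methoxymethoxy)-6-methylcyclohepta-2,4,6-trien-1-one F8. The hindered metathesis is then run with a large excess of the small, volatile bromide 10 to give the bromo diol F9. 2,2-Dimethoxypropane with pyridinium p-toluenesulfonate gives the trans-acetonide F10. Zinc insertion as in step 8 gives the alkylzinc bromide F11, and Negishi coupling with 8 gives the acetonide of 20 F12. Aqueous HCl in methanol removes the acetonide and both methoxymethyl groups, and the route is rejoined at 21.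

**Further compounds**
F1 | step 16 | 5,6-di-O-acetate of 20 | COCOc1cc(OC)c(=O)cc(C)c1C[C@@H](C)/C=C/[C@@H](OC(C)=O)[C@H](OC(C)=O)/C=C/CCc1c(C)cc(=O)c(OC)cc1OCOC
F2 | step 16 | 5,6-di-O-acetate of 21 | Cc1cc(=O)c(OC)cc(O)c1C[C@@H](C)/C=C/[C@@H](OC(C)=O)[C@H](OC(C)=O)/C=C/CCc1c(C)cc(=O)c(OC)cc1O
F3 | step 5 | rac-7,7-dichloro-1-(methoxymethoxy)-6-methylbicyclo[4.1.0]hept-3-ene | COCO[C@]12CC=CC[C@@]1(C)C2(Cl)Cl
F4 | step 5 | rac-7,7-dichloro-1-(methoxymethoxy)-6-methylbicyclo[4.1.0]heptane-3,4-diol | COCO[C@]12C[C@H](O)[C@H](O)C[C@@]1(C)C2(Cl)Cl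
F5 | step 5 | rac-7,7-dichloro-1-(methoxymethoxy)-6-methylbicyclo[4.1.0]heptane-3,4-dione | COCO[C@]12CC(=O)C(=O)C[C@@]1(C)C2(Cl)Cl
F6 | step 5 | 5-chloro-2-hydroxy-4-(methoxymethoxy)-6-methylcyclohepta-2,4,6-trien-1-one | COCOc1cc(O)c(=O)cc(C)c1Cl
F7 | step 5 | 5-chloro-2-methoxy-4-(methoxymethoxy)-6-methylcyclohepta-2,4,6-trien-1-one | COCOc1cc(OC)c(=O)cc(C)c1Cl
F8 | step 13 | 5-[(3E,5R,6R)-5,6-dihydroxyocta-3,7-dien-1-yl]-2-methoxy-4-(methoxymethoxy)-6-methylcyclohepta-2,4,6-trien-1-one | COCOc1cc(OC)c(=O)cc(C)c1CC/C=C/[C@@H](O)[C@H](O)C=C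
F9 | step 13 | 5-[(3E,5R,6R,7E,9S)-10-bromo-5,6-dihydroxy-9-methyldeca-3,7-dien-1-yl]-2-methoxy-4-(methoxymethoxy)-6-methylcyclohepta-2,4,6-trien-1-one | BrC[C@@H](C)/C=C/[C@@H](O)[C@H](O)/C=C/CCc1c(C)cc(=O)c(OC)cc1OCOC
F10 | step 13 | trans-acetonide (2,2-dimethyl-1,3-dioxolane) of F9 | BrC[C@@H](C)/C=C/[C@H]1OC(C)(C)O[C@@H]1/C=C/CCc1c(C)cc(=O)c(OC)cc1OCOC
F11 | step 13 | alkylzinc bromide from F10 | Br[Zn]C[C@@H](C)/C=C/[C@H]1OC(C)(C)O[C@@H]1/C=C/CCc1c(C)cc(=O)c(OC)cc1OCOC
F12 | step 13 | 5,6-O-isopropylidene acetal of 20 | COCOc1cc(OC)c(=O)cc(C)c1C[C@@H](C)/C=C/[C@H]1OC(C)(C)O[C@@H]1/C=C/CCc1c(C)cc(=O)c(OC)cc1OCOC
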